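**Assumption:** the target SMILES has no stereocentres and no E/Z-stereogenic double bond (the prenyl alkene carries two identical methyls), so the compound is achiral and no stereocontrol is needed.

## Retrosynthetic overview

1. Target ⇐ chelation-controlled 5-O-demethylation and MOM removal of a fully protected 6-prenyl isoflavone.
2. The 4-pyranone ring (C3–C4 and O1–C2 bonds) is the only ring built. It is closed in the convergent step by Rh(III) aldehyde C–H activation of a salicylaldehyde (A ring) and annulation with a 4-aryl-1-tosyl-1,2,3-triazole (B ring plus C2/C3). This is the proposed new step.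
3. A-ring salicylaldehyde ⇐ ortho-formylation of a C2-symmetric 3,5-dimethoxy-4-prenylphenol ⇐ Ir-catalysed meta C–H borylation/oxidation ⇐ ortho-lithiation/prenylation of 1,3-dimethoxybenzene ⇐ resorcinol.
4. Triazole ⇐ CuAAC of an aryl alkyne ⇐ Sonogashira coupling of 4-iodoresorcinol bis-MOM ether with ethynyltrimethylsilane ⇐ resorcinol.
5. Both benzene rings come intact from resorcinol; symmetry of the A-ring phenol removes any 6- versus 8-prenyl ambiguity.

## Route

**Branch A (A ring)**

Step 1
Reactants: 1 resorcinol (benzene-1,3-diol)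
Product: 2 1,3-dimethoxybenzene
Conditions: MeI (2.5 equiv), K2CO3, DMF, rt → 40 °C
Reagents that add atoms: iodomethane, CI
Why: Williamson O-methylation of both phenols; it installs the two equivalent OMe groups (future 5-O and 7-O) that flank the ortho-metalation site.

Step 2
Reactants: 2 1,3-dimethoxybenzene; 3 prenyl bromide (1-bromo-3-methylbut-2-ene)
Product: 4 1,3-dimethoxy-2-(3-methylbut-2-en-1-yl)benzene
Conditions: n-BuLi, THF, 0 °C → rt; CuI (10 mol %), then 3, −78 °C → rt
Reagents that add atoms: none beyond reactant 3
Why: Directed ortho-metalation occurs at C2 between the two OMe groups, and Cu-assisted SN2 allylation of the aryllithium gives the linear prenyl arene.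

Step 3
Reactants: 4 1,3-dimethoxy-2-(3-methylbut-2-en-1-yl)benzene
Product: 5 2-[3,5-dimethoxy-4-(3-methylbut-2-en-1-yl)phenyl]-4,4,5,5-tetramethyl-1,3,2-dioxaborolane
Conditions: [Ir(OMe)(cod)]2 (1.5 mol %), dtbpy (3 mol %), B2pin2 (0.8 equiv), MTBE, 60 °C
Reagents that add atoms: bis(pinacolato)diboron, CC1(C)OB(OC1(C)C)B1OC(C)(C)C(C)(C)O1
Why: Sterically controlled Ir-catalysed aromatic C–H borylation; C5–H is the only ring C–H without an ortho substituent, and the trisubstituted alkene is a poor substrate for Ir–boryl addition.

Step 4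
Reactants: 5 aryl pinacol boronate
Product: 6 3,5-dimethoxy-4-(3-methylbut-2-en-1-yl)phenol
Conditions: 30 % H2O2, aq NaOH, THF, 0 °C → rt
Reagents that add atoms: hydrogen peroxide, OO
Why: Oxidative ipso-hydroxylation of the arylboronate (1,2-aryl shift in the peroxyborate); basic peroxide does not epoxidise the unactivated prenyl alkene.

Step 5
Reactants: 6 3,5-dimethoxy-4-(3-methylbut-2-en-1-yl)phenol
Product: 7 6-hydroxy-2,4-dimethoxy-3-(3-methylbut-2-en-1-yl)benzaldehyde
Conditions: MgCl2, Et3N, (CH2O)n, MeCN, reflux
Reagents that add atoms: paraformaldehyde (formaldehyde), C=O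
Why: Casnati–Skattebøl Mg-phenoxide ortho-formylation; the two ortho positions are equivalent by symmetry and the para position is blocked, so one regioisomer forms under acid-free conditions.

**Branch B (B ring plus C2/C3)**

Step 6
Reactants: 1 resorcinol
Product: 8 1,3-bis(methoxymethoxy)benzene
Conditions: MOMCl (2.4 equiv), i-Pr2NEt, CH2Cl2, 0 °C → rt
Reagents that add atoms: chloromethyl methyl ether, COCCl
Why: Standard MOM acetal protection of both phenols; MOM is base-stable and inert to Pd, Cu and Rh.

Step 7
Reactants: 8 1,3-bis(methoxymethoxy)benzene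
Product: 9 1-iodo-2,4-bis(methoxymethoxy)benzene
Conditions: NIS (1.0 equiv), MeCN, 0 °C → rt, dark
Reagents that add atoms: N-iodosuccinimide, O=C1CCC(=O)N1I
Why: Electrophilic aromatic iodination of the activated ring at C4 (para to one OMOM, ortho to the other); the C2 site between the two OMOM groups is hindered.

Step 8
Reactants: 9 1-iodo-2,4-bis(methoxymethoxy)benzene; 10 ethynyltrimethylsilane
Product: 11 {[2,4-bis(methoxymethoxy)phenyl]ethynyl}trimethylsilane
Conditions: PdCl2(PPh3)2 (2 mol %), CuI (4 mol %), Et3N/THF, rt → 40 °C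
Reagents that add atoms: none beyond reactant 10
Why: Sonogashira coupling of an aryl iodide with a silyl-capped alkyne.

Step 9
Reactants: 11 aryl(trimethylsilyl)alkyne
Product: 12 1-ethynyl-2,4-bis(methoxymethoxy)benzene
Conditions: K2CO3, MeOH, rt
Reagents that add atoms: none
Why: Methoxide-mediated protodesilylation of the C(sp)–Si bond; MOM ethers are stable to base.

Step 10
Reactants: 12 1-ethynyl-2,4-bis(methoxymethoxy)benzene
Product: 13 4-[2,4-bis(methoxymethoxy)phenyl]-1-(4-methylbenzenesulfonyl)-1H-1,2,3-triazole
Conditions: TsN3 (1.0 equiv), CuTC (10 mol %), toluene, 0 °C → rt; used promptly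
Reagents that add atoms: tosyl azide, Cc1ccc(cc1)S(=O)(=O)N=[N+]=[N-]
Why: Cu-catalysed azide–alkyne cycloaddition gives only the 1-sulfonyl-4-aryl triazole, a bench-stable precursor of an α-aryl azavinyl carbene.

**Union and end game**

Step 11
Reactants: 7 6-hydroxy-2,4-dimethoxy-3-(3-methylbut-2-en-1-yl)benzaldehyde; 13 N-tosyl triazole
Product: 14 3-[2,4-bis(methoxymethoxy)phenyl]-5,7-dimethoxy-6-(3-methylbut-2-en-1-yl)-4H-chromen-4-one
Conditions: [Cp*Rh(MeCN)3](SbF6)2 (5 mol %), CsOPiv (30 mol %), 4 Å MS, DCE, 80 °C, slow addition of 13 (1.3 equiv)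
Reagents that add atoms: none
Why: Proposed new method: Cp*Rh(III)-catalysed redox-neutral [4+2] annulation of a salicylaldehyde with a 4-aryl-1-sulfonyl-1,2,3-triazole. Phenoxide-assisted aldehyde C–H rhodation gives a five-membered acyl-rhodacycle; 13, in ring–chain equilibrium with its α-diazo N-tosylimine, forms a Rh azavinyl carbene; 1,1-migratory insertion of the acyl group into the carbene makes the C4–C3 bond at the aryl-bearing carbon, so only the 3-aryl isomer can form; protonolysis by PivOH releases the 2-aryl-3-(tosylamino)enone (N-tosylimine tautomer); the phenol adds to the imine carbon (O1–C2 bond) and E1cB loss of TsNH2 aromatises the pyranone, with N2 and TsNH2 as the only by-products and no oxidant to threaten the prenyl alkene. Closest known reaction type: Cp*Rh(III) aldehyde C–H activation/carbene-insertion annulations of salicylaldehydes with diazo compounds or sulfoxonium ylides (giving 2-substituted chromones), combined with Rh azavinyl-carbene chemistry of N-sulfonyl triazoles and the classical o-hydroxyaryl enaminone → chromone cyclisation.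

Step 12
Reactants: 14 bis-MOM isoflavone
Product: 15 3-(2,4-dihydroxyphenyl)-5,7-dimethoxy-6-(3-methylbut-2-en-1-yl)-4H-chromen-4-one
Conditions: 3 M aq HCl/MeOH (1:5), 45 °C
Reagents that add atoms: none
Why: Acid-catalysed acetal (MOM) cleavage; it is done while the prenyl group is flanked by two OMe groups, so there is no free ortho-OH and acid-induced chroman formation is impossible.

Step 13
Reactants: 15 5,7-dimethoxy isoflavone
Product: 16 7-O-methylluteone, 3-(2,4-dihydroxyphenyl)-5-hydroxy-7-methoxy-6-(3-methylbut-2-en-1-yl)-4H-chromen-4-one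
Conditions: MgI2·OEt2 (4 equiv), THF, 60 °C; cold aq NH4Cl/Na2S2O3 work-up
Reagents that add atoms: none
Why: Chelation-controlled demethylation; Mg bridges C4=O and the peri 5-OMe and iodide removes only that methyl, leaving the 7-OMe, while the aprotic conditions spare the prenyl group next to the new Mg-chelated 5-oxygen.

## Compound list

1 | resorcinol | Oc1cccc(O)c1 | starting material
2 | 1,3-dimethoxybenzene | COc1cccc(OC)c1 | intermediate
3 | prenyl bromide (1-bromo-3-methylbut-2-ene) | BrCC=C(C)C | starting material
4 | 1,3-dimethoxy-2-(3-methylbut-2-en-1-yl)benzene | COc1cccc(OC)c1CC=C(C)C | intermediate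
5 | 2-[3,5-dimethoxy-4-(3-methylbut-2-en-1-yl)phenyl]-4,4,5,5-tetramethyl-1,3,2-dioxaborolane | COc1cc(B2OC(C)(C)C(C)(C)O2)cc(OC)c1CC=C(C)C | intermediate
6 | 3,5-dimethoxy-4-(3-methylbut-2-en-1-yl)phenol | COc1cc(O)cc(OC)c1CC=C(C)C | intermediate
7 | 6-hydroxy-2,4-dimethoxy-3-(3-methylbut-2-en-1-yl)benzaldehyde | O=Cc1c(O)cc(OC)c(CC=C(C)C)c1OC | intermediate
8 | 1,3-bis(methoxymethoxy)benzene | COCOc1cccc(OCOC)c1 | intermediate
9 | 1-iodo-2,4-bis(methoxymethoxy)benzene | COCOc1ccc(I)c(OCOC)c1 | intermediate
10 | ethynyltrimethylsilane | C#C[Si](C)(C)C | starting material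
11 | {[2,4-bis(methoxymethoxy)phenyl]ethynyl}trimethylsilane | COCOc1ccc(C#C[Si](C)(C)C)c(OCOC)c1 | intermediate
12 | 1-ethynyl-2,4-bis(methoxymethoxy)benzene | COCOc1ccc(C#C)c(OCOC)c1 | intermediate
13 | 4-[2,4-bis(methoxymethoxy)phenyl]-1-(4-methylbenzenesulfonyl)-1H-1,2,3-triazole | COCOc1ccc(-c2cn(nn2)S(=O)(=O)c3ccc(C)cc3)c(OCOC)c1 | intermediate
14 | 3-[2,4-bis(methoxymethoxy)phenyl]-5,7-dimethoxy-6-(3-methylbut-2-en-1-yl)-4H-chromen-4-one | COCOc1ccc(-c2coc3cc(OC)c(CC=C(C)C)c(OC)c3c2=O)c(OCOC)c1 | intermediate
15 | 3-(2,4-dihydroxyphenyl)-5,7-dimethoxy-6-(3-methylbut-2-en-1-yl)-4H-chromen-4-one | COc1cc2occ(-c3ccc(O)cc3O)c(=O)c2c(OC)c1CC=C(C)C | intermediate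
16 | 7-O-methylluteone | COc1cc2occ(-c3ccc(O)cc3O)c(=O)c2c(O)c1CC=C(C)C | target

## Summary

**Total step count:** 13

**Longest linear sequence:** 8 (steps 1–5 then 11–13; the B branch, steps 6–10 then 11–13, is also 8)

**Steps most likely to fail, with fallbacks**

1. **Step 11 (proposed Rh(III) aldehyde C–H/azavinyl-carbene annulation).** Risks are carbene O–H insertion or sulfonyl transfer to the phenol, acyl-Rh decarbonylation, and incomplete TsNH2 elimination.
   Fallback (known chemistry): convert 7 to the 2-hydroxyacetophenone (MeMgBr, then MnO2), form the enaminone with DMF-DMA, cyclise with I2 to 3-iodo-5,7-dimethoxy-6-prenylchromone, and join it by Suzuki–Miyaura coupling with 2,4-bis(methoxymethoxy)phenylboronic ester (from 9 by Miyaura borylation) to reach 14.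

2. **Step 3 (Ir C–H borylation in the presence of the prenyl alkene).** Risks are alkene hydroboration or isomerisation by HBpin/Ir–H.
   Fallback: install the oxygen before the prenyl group. Borylate and oxidise 2 to 3,5-dimethoxyphenol, protect it as the TIPS ether, lithiate between the two OMe groups, prenylate, and remove TIPS with TBAF to give 6.

3. **Step 13 (selective 5-O-demethylation next to the prenyl group with free B-ring phenols).** Risks are incomplete reaction or Lewis-acid-induced prenyl cyclisation to a chroman.
   Fallback: replace selective demethylation with selective methylation. Run branch A from 8 (A-ring oxygens as MOM) and carry the B ring as TIPS ethers; after the annulation remove the A-ring MOM groups, methylate only the non-chelated 7-OH (MeI, K2CO3, 1 equiv; the hydrogen-bonded 5-OH does not react), then remove TIPS with TBAF.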